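**Retrosynthetic overview**
- Target ⇐ catalyst-controlled reduction of the side-ring enone and equatorial methyl addition to the benzoxepinone carbonyl of a bicyclic diketone.
- Bicyclic diketone ⇐ one operation that first joins the two halves (vinylogous Mukaiyama–Michael addition) and then closes the oxepane and the cyclohexanone together (diepoxide oxa-/carbacyclisation).
- Left half ⇐ a diepoxy vinyl ketone from (E)-geranylacetone (double Shi epoxidation, α-methylenation).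
- Right half ⇐ the silyl dienol ether of a (4R)-cyclohexenone built on a valinol-derived Meyers lactam (quaternary carbon by double alkylation, ring by aldol condensation).
- Ring order: side cyclohexene ring first (aldol), then the oxepane and the cyclohexane of the bicycle together in the key step.

Assumption: (E)-geranylacetone (≥97 % E), (S)-valinol and 5-oxoheptanoic acid are bought as such; locants C3, C5a, C6, C7, C9a refer to the 1-benzoxepine numbering of the target's bicycle.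

**Route**

Step 1
Reactants: 1 (E)-geranylacetone
Product: 2 (5R,6R,9R)-5,6:9,10-diepoxy-6,10-dimethylundecan-2-one
Conditions: 1,2:4,5-di-O-isopropylidene-β-D-erythro-2,3-hexodiulo-2,6-pyranose (Shi ketone, 0.3 equiv per alkene), KHSO5 (Oxone), K2CO3, Bu4NHSO4, Na2B4O7 buffer pH 10.5, MeCN/CH2(OMe)2/H2O, 0 °C; Et3N-washed silica
Reagents that add atoms: potassium peroxymonosulfate (KHSO5), [K+].[O-]S(=O)(=O)OO
Why: Shi asymmetric epoxidation: the dioxirane of the D-fructose-derived ketone adds to both trisubstituted alkenes through the spiro transition state and gives the (R,R)- and (R)-epoxides under reagent control (they become C9a/C5a and C3 of the bicycle), while the ketone is inert at pH 10.5.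

Step 2
Reactants: 2 (5R,6R,9R)-5,6:9,10-diepoxy-6,10-dimethylundecan-2-one
Product: 5 (6R,7R,10R)-6,7:10,11-diepoxy-7,11-dimethyldodec-1-en-3-one, via Mannich base 3 (not isolated), via ammonium iodide 4 (not isolated)
Conditions: LiN(iPr)2, THF, −78 °C; (CH2=NMe2)I, −78 → 0 °C; MeI, CH2Cl2, rt; aq. NaHCO3, rt
Reagents that add atoms: Eschenmoser's salt (N,N-dimethylmethyleneiminium iodide), C=[N+](C)C.[I-]
Why: Eschenmoser α-methylenation: kinetic deprotonation at the methyl group, Mannich reaction, N-methylation and E1cB elimination give the vinyl ketone, and the trisubstituted epoxides tolerate the cold amide base and the weak base of the elimination.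

Step 3
Reactants: 6 (S)-valinol; 7 5-oxoheptanoic acid
Product: 8 (3S,8aR)-8a-ethyl-3-(propan-2-yl)hexahydro-5H-[1,3]oxazolo[3,2-a]pyridin-5-one
Conditions: toluene, reflux, Dean–Stark trap
Reagents that add atoms: none
Why: Meyers bicyclic lactam formation (N,O-ketalisation then lactamisation); under thermodynamic control the angular ethyl group lies cis to the isopropyl group, so C8a is set by the valinol stereocentre.

Step 4
Reactants: 8 (3S,8aR)-8a-ethyl-3-(propan-2-yl)hexahydro-5H-[1,3]oxazolo[3,2-a]pyridin-5-one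
Product: 9 (3S,8aR)-8a-ethyl-6-(4-methylpent-3-en-1-yl)-3-(propan-2-yl)hexahydro-5H-[1,3]oxazolo[3,2-a]pyridin-5-one (C6 epimers)
Conditions: LiN(iPr)2, THF/DMPU, −78 °C; 5-bromo-2-methylpent-2-ene, −78 → −20 °C
Reagents that add atoms: 5-bromo-2-methylpent-2-ene, CC(C)=CCCBr
Why: alkylation of the lactam lithium enolate with a primary bromide; the C6 configuration is irrelevant because this centre is re-enolised in step 5.

Step 5
Reactants: 9 (3S,8aR)-8a-ethyl-6-(4-methylpent-3-en-1-yl)-3-(propan-2-yl)hexahydro-5H-[1,3]oxazolo[3,2-a]pyridin-5-one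
Product: 10 (3S,6R,8aR)-8a-ethyl-6-methyl-6-(4-methylpent-3-en-1-yl)-3-(propan-2-yl)hexahydro-5H-[1,3]oxazolo[3,2-a]pyridin-5-one
Conditions: LiN(iPr)2, THF, −78 °C; MeI, −78 °C; chromatography
Reagents that add atoms: iodomethane, CI
Why: Meyers endo-selective alkylation: the lactam enolate takes up MeI on the face anti to the angular ethyl group, which sets the quaternary carbon (6R, the later side-ring C6); the minor epimer is removed by chromatography.

Step 6
Reactants: 10 (3S,6R,8aR)-8a-ethyl-6-methyl-6-(4-methylpent-3-en-1-yl)-3-(propan-2-yl)hexahydro-5H-[1,3]oxazolo[3,2-a]pyridin-5-one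
Product: 13 (4R)-2,3,4-trimethyl-4-(4-methylpent-3-en-1-yl)cyclohex-2-en-1-one, via carbinolamine 11 (not isolated), via diketone 12 (not isolated)
Conditions: MeLi, THF, −78 → 0 °C; 1 M aq. Bu4NH2PO4, EtOH, reflux; KOH, EtOH, rt
Reagents that add atoms: methyllithium, [Li]C; water, O
Why: Meyers cyclohexenone synthesis: MeLi adds to the non-enolisable lactam carbonyl, buffered hydrolysis frees the 1,5-diketone and the auxiliary, and aldol condensation of the ethyl-ketone CH2 onto the acetyl carbonyl gives the more substituted (tetrasubstituted) enone without touching the quaternary centre.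

Step 7
Reactants: 13 (4R)-2,3,4-trimethyl-4-(4-methylpent-3-en-1-yl)cyclohex-2-en-1-one
Product: 14 tert-butyl{[(4R)-2,4-dimethyl-3-methylidene-4-(4-methylpent-3-en-1-yl)cyclohex-1-en-1-yl]oxy}dimethylsilane
Conditions: MeMgBr (1.3 equiv), FeCl3 (3 mol %), Et2O, −20 → 0 °C; TBSCl, Et3N, DMPU, 0 °C → rt
Reagents that add atoms: tert-butyldimethylsilyl chloride, CC(C)(C)[Si](C)(C)Cl
Why: Kharasch-type (iron-catalysed Grignard) thermodynamic enolisation removes a proton from the C3 methyl group, the only γ-position that carries hydrogen, and O-silylation of the linear dienolate gives the extended silyl dienol ether.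

Step 8
Reactants: 5 (6R,7R,10R)-6,7:10,11-diepoxy-7,11-dimethyldodec-1-en-3-one; 14 tert-butyl{[(4R)-2,4-dimethyl-3-methylidene-4-(4-methylpent-3-en-1-yl)cyclohex-1-en-1-yl]oxy}dimethylsilane
Product: 17 (3R,5aR,6R,9aR)-3-hydroxy-2,2,5a-trimethyl-6-{2-[(6R)-2,6-dimethyl-6-(4-methylpent-3-en-1-yl)-3-oxocyclohex-1-en-1-yl]ethyl}octahydro-1-benzoxepin-7(2H)-one, via TBS enol ether 15 (not isolated), via TMS ether 16 (not isolated)
Conditions: 14 (1.3 equiv), 2,6-di-tert-butyl-4-methylpyridine (2 equiv), CH2Cl2, −78 °C; TBSOTf (0.1 equiv), 30 min; then TMSOTf (1.5 equiv), −78 °C, 1 h; aq. NaHCO3; K2CO3 (cat.), MeOH, rt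
Reagents that add atoms: none
Why: Proposed new method: a silyl-triflate-catalysed vinylogous Mukaiyama–Michael addition (closest known type: γ-selective addition of silyl dienol ethers to vinyl ketones) joins the exocyclic CH2 of 14 to the enone terminus of 5 and, by silyl transfer, leaves the regiodefined (Z)-TBS enol ether 15 with the ketone oxygen masked; the stronger TMSOTf then silylates the terminal epoxide, the inner epoxide oxygen opens it at the tertiary carbon to close the oxepane and form an epoxonium ion, and the enol ether carbon attacks the tertiary epoxonium carbon with inversion through a chair (closest known type: TMSOTf-promoted tandem oxa-/carbacyclisation of diepoxy silyl enol ethers), so both rings form together with C3 and C9a taken from the Shi epoxides, C5a set by the anti opening and C6 by the chair (equatorial side chain, secured by base equilibration next to the ketone).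

Step 9
Reactants: 17 (3R,5aR,6R,9aR)-3-hydroxy-2,2,5a-trimethyl-6-{2-[(6R)-2,6-dimethyl-6-(4-methylpent-3-en-1-yl)-3-oxocyclohex-1-en-1-yl]ethyl}octahydro-1-benzoxepin-7(2H)-one
Product: 18 (4R)-3-{2-[(3R,5aR,6R,7S,9aR)-3,7-dihydroxy-2,2,5a,7-tetramethyldecahydro-1-benzoxepin-6-yl]ethyl}-2,4-dimethyl-4-(4-methylpent-3-en-1-yl)cyclohex-2-en-1-one
Conditions: MeMgBr (3.5 equiv), THF/toluene, −78 → −30 °C; aq. NH4Cl
Reagents that add atoms: methylmagnesium bromide, C[Mg]Br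
Why: Grignard 1,2-addition: the saturated ring ketone is more electrophilic than the tetrasubstituted enone (as in additions to the Wieland–Miescher ketone), and because the axial face is blocked by the syn-axial C5a methyl group the nucleophile enters equatorially, giving the equatorial methyl and axial hydroxyl group (7S).

Step 10
Reactants: 18 (4R)-3-{2-[(3R,5aR,6R,7S,9aR)-3,7-dihydroxy-2,2,5a,7-tetramethyldecahydro-1-benzoxepin-6-yl]ethyl}-2,4-dimethyl-4-(4-methylpent-3-en-1-yl)cyclohex-2-en-1-one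
Product: 19 (3R,5aR,6R,7S,9aR)-6-{2-[(3S,6R)-3-hydroxy-2,6-dimethyl-6-(4-methylpent-3-en-1-yl)cyclohex-1-en-1-yl]ethyl}-2,2,5a,7-tetramethyldecahydro-1-benzoxepine-3,7-diol
Conditions: (R)-1-methyl-3,3-diphenyltetrahydro-1H,3H-pyrrolo[1,2-c][1,3,2]oxazaborole ((R)-Me-CBS, 0.5 equiv), catecholborane (3 equiv), toluene, −78 → −40 °C; MeOH; aq. NaOH wash
Reagents that add atoms: none
Why: Corey–Bakshi–Shibata reduction: the (R)-oxazaborolidine binds the ketone with the alkene-bearing side as the large group and delivers hydride to give the (S)-allylic alcohol under catalyst control, and catecholborane at low temperature leaves the trisubstituted alkene untouched.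

**Compound list**
1 | (5E)-6,10-dimethylundeca-5,9-dien-2-one ((E)-geranylacetone) | CC(=O)CC/C=C(\C)CCC=C(C)C | starting material
2 | (5R,6R,9R)-5,6:9,10-diepoxy-6,10-dimethylundecan-2-one | CC(=O)CC[C@H]1O[C@]1(C)CC[C@H]1OC1(C)C | intermediate
3 | (6R,7R,10R)-1-(dimethylamino)-6,7:10,11-diepoxy-7,11-dimethyldodecan-3-one (Mannich base) | CN(C)CCC(=O)CC[C@H]1O[C@]1(C)CC[C@H]1OC1(C)C | intermediate
4 | (6R,7R,10R)-6,7:10,11-diepoxy-N,N,N,7,11-pentamethyl-3-oxododecan-1-aminium iodide | C[N+](C)(C)CCC(=O)CC[C@H]1O[C@]1(C)CC[C@H]1OC1(C)C.[I-] | intermediate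
5 | (6R,7R,10R)-6,7:10,11-diepoxy-7,11-dimethyldodec-1-en-3-one | C=CC(=O)CC[C@H]1O[C@]1(C)CC[C@H]1OC1(C)C | intermediate
6 | (2S)-2-amino-3-methylbutan-1-ol ((S)-valinol) | CC(C)[C@H](N)CO | starting material
7 | 5-oxoheptanoic acid | CCC(=O)CCCC(=O)O | starting material
8 | (3S,8aR)-8a-ethyl-3-(propan-2-yl)hexahydro-5H-[1,3]oxazolo[3,2-a]pyridin-5-one | CC[C@@]12CCCC(=O)N1[C@@H](C(C)C)CO2 | intermediate
9 | (3S,8aR)-8a-ethyl-6-(4-methylpent-3-en-1-yl)-3-(propan-2-yl)hexahydro-5H-[1,3]oxazolo[3,2-a]pyridin-5-one (C6 epimers) | CC[C@@]12CCC(CCC=C(C)C)C(=O)N1[C@@H](C(C)C)CO2 | intermediate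
10 | (3S,6R,8aR)-8a-ethyl-6-methyl-6-(4-methylpent-3-en-1-yl)-3-(propan-2-yl)hexahydro-5H-[1,3]oxazolo[3,2-a]pyridin-5-one | CC[C@@]12CC[C@@](C)(CCC=C(C)C)C(=O)N1[C@@H](C(C)C)CO2 | intermediate
11 | (3S,6R,8aR)-8a-ethyl-5,6-dimethyl-6-(4-methylpent-3-en-1-yl)-3-(propan-2-yl)hexahydro-5H-[1,3]oxazolo[3,2-a]pyridin-5-ol (C5 epimers) | CC[C@@]12CC[C@@](C)(CCC=C(C)C)C(C)(O)N1[C@@H](C(C)C)CO2 | intermediate
12 | (3R)-3-methyl-3-(4-methylpent-3-en-1-yl)octane-2,6-dione | CC(=O)[C@](C)(CCC=C(C)C)CCC(=O)CC | intermediate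
13 | (4R)-2,3,4-trimethyl-4-(4-methylpent-3-en-1-yl)cyclohex-2-en-1-one | CC(C)=CCC[C@]1(C)CCC(=O)C(C)=C1C | intermediate
14 | tert-butyl{[(4R)-2,4-dimethyl-3-methylidene-4-(4-methylpent-3-en-1-yl)cyclohex-1-en-1-yl]oxy}dimethylsilane | CC(C)=CCC[C@]1(C)CCC(O[Si](C)(C)C(C)(C)C)=C(C)C1=C | intermediate
15 | (4R)-3-[(3Z)-4-{[tert-butyl(dimethyl)silyl]oxy}-6-[(2R,3R)-3-{2-[(2R)-3,3-dimethyloxiran-2-yl]ethyl}-3-methyloxiran-2-yl]hex-3-en-1-yl]-2,4-dimethyl-4-(4-methylpent-3-en-1-yl)cyclohex-2-en-1-one | CC(C)=CCC[C@]1(C)CCC(=O)C(C)=C1CC/C=C(\O[Si](C)(C)C(C)(C)C)CC[C@H]1O[C@]1(C)CC[C@H]1OC1(C)C | intermediate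
16 | (3R,5aR,6R,9aR)-2,2,5a-trimethyl-6-{2-[(6R)-2,6-dimethyl-6-(4-methylpent-3-en-1-yl)-3-oxocyclohex-1-en-1-yl]ethyl}-3-[(trimethylsilyl)oxy]octahydro-1-benzoxepin-7(2H)-one | CC(C)=CCC[C@]1(C)CCC(=O)C(C)=C1CC[C@@H]1[C@@]2(C)CC[C@@H](O[Si](C)(C)C)C(C)(C)O[C@@H]2CCC1=O | intermediate
17 | (3R,5aR,6R,9aR)-3-hydroxy-2,2,5a-trimethyl-6-{2-[(6R)-2,6-dimethyl-6-(4-methylpent-3-en-1-yl)-3-oxocyclohex-1-en-1-yl]ethyl}octahydro-1-benzoxepin-7(2H)-one | CC(C)=CCC[C@]1(C)CCC(=O)C(C)=C1CC[C@@H]1[C@@]2(C)CC[C@@H](O)C(C)(C)O[C@@H]2CCC1=O | intermediate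
18 | (4R)-3-{2-[(3R,5aR,6R,7S,9aR)-3,7-dihydroxy-2,2,5a,7-tetramethyldecahydro-1-benzoxepin-6-yl]ethyl}-2,4-dimethyl-4-(4-methylpent-3-en-1-yl)cyclohex-2-en-1-one | CC(C)=CCC[C@]1(C)CCC(=O)C(C)=C1CC[C@@H]1[C@@]2(C)CC[C@@H](O)C(C)(C)O[C@@H]2CC[C@]1(C)O | intermediate
19 | (3R,5aR,6R,7S,9aR)-6-{2-[(3S,6R)-3-hydroxy-2,6-dimethyl-6-(4-methylpent-3-en-1-yl)cyclohex-1-en-1-yl]ethyl}-2,2,5a,7-tetramethyldecahydro-1-benzoxepine-3,7-diol | CC(C)=CCC[C@]1(C)CC[C@H](O)C(C)=C1CC[C@@H]1[C@@]2(C)CC[C@@H](O)C(C)(C)O[C@@H]2CC[C@]1(C)O | target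

**Step count**
Total: 10 steps. Longest linear sequence: 8 steps (steps 3 to 10, from 6 and 7).

**Steps most likely to fail, with fallbacks**

Step 8. Risk: the free vinyl ketone oxygen or the silyl triflate may open an epoxide before the Michael addition is complete, or the two events may not telescope. The fallback joins the halves by olefin metathesis and makes the enol silane under neutral conditions. It sets out from 10 and 5. CH2=CHCH2MgBr adds to 10 to give the carbinolamine (3S,6R,8aR)-8a-ethyl-6-methyl-6-(4-methylpent-3-en-1-yl)-3-(propan-2-yl)-5-(prop-2-en-1-yl)hexahydro-5H-[1,3]oxazolo[3,2-a]pyridin-5-ol F1. Buffered hydrolysis (Bu4NH2PO4) releases the diketone (5R)-5-methyl-5-(4-methylpent-3-en-1-yl)dec-1-ene-4,8-dione F2, which closes to (4R)-2,4-dimethyl-4-(4-methylpent-3-en-1-yl)-3-(prop-2-en-1-yl)cyclohex-2-en-1-one F3. Cross-metathesis of F3 with 5 (second-generation Hoveyda–Grubbs catalyst, RuCl2(H2IMes)(=CH-C6H4-2-OiPr), CH2Cl2, 40 °C) gives the enone (4R)-3-[(2E)-6-[(2R,3R)-3-{2-[(2R)-3,3-dimethyloxiran-2-yl]ethyl}-3-methyloxiran-2-yl]-4-oxohex-2-en-1-yl]-2,4-dimethyl-4-(4-methylpent-3-en-1-yl)cyclohex-2-en-1-one F4. RhCl(PPh3)3-catalysed 1,4-hydrosilylation with Et3SiH, selective for the disubstituted enone, gives the silyl enol ether (4R)-3-[(3Z)-6-[(2R,3R)-3-{2-[(2R)-3,3-dimethyloxiran-2-yl]ethyl}-3-methyloxiran-2-yl]-4-[(triethylsilyl)oxy]hex-3-en-1-yl]-2,4-dimethyl-4-(4-methylpent-3-en-1-yl)cyclohex-2-en-1-one F5. TMSOTf and 2,6-di-tert-butyl-4-methylpyridine at −78 °C then give 16, and K2CO3 in MeOH returns to the route at 17.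

Step 9. Risk: the Grignard reagent may also add to the enone carbonyl. The fallback removes the second ketone temporarily by redox instead of relying on a rate difference. It sets out from 17. NaBH4 with CeCl3·7H2O in MeOH at −78 °C reduces only the conjugated ketone and gives (3R,5aR,6R,9aR)-3-hydroxy-6-{2-[(6R)-3-hydroxy-2,6-dimethyl-6-(4-methylpent-3-en-1-yl)cyclohex-1-en-1-yl]ethyl}-2,2,5a-trimethyloctahydro-1-benzoxepin-7(2H)-one F6 (both carbinol epimers). MeMgBr then has a single ketone to attack and gives (3R,5aR,6R,7S,9aR)-6-{2-[(6R)-3-hydroxy-2,6-dimethyl-6-(4-methylpent-3-en-1-yl)cyclohex-1-en-1-yl]ethyl}-2,2,5a,7-tetramethyldecahydro-1-benzoxepine-3,7-diol F7 (both carbinol epimers). MnO2 in CH2Cl2 oxidises only the allylic alcohol and returns to the route at 18.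

Step 6. Risk: the diketone may condense the other way (acetyl CH3 onto the ethyl ketone), or MeLi may add poorly to the hindered lactam. The fallback closes the ring onto an aldehyde, which cannot enolise, and adds the ring methyl afterwards. It sets out from 10. NaAlH2(OCH2CH2OMe)2 in toluene reduces the lactam carbonyl to the carbinolamine (3S,6R,8aR)-8a-ethyl-6-methyl-6-(4-methylpent-3-en-1-yl)-3-(propan-2-yl)hexahydro-5H-[1,3]oxazolo[3,2-a]pyridin-5-ol F8. Bu4NH2PO4 hydrolysis gives the keto aldehyde (2R)-2-methyl-2-(4-methylpent-3-en-1-yl)-5-oxoheptanal F9, which can only condense to (4R)-2,4-dimethyl-4-(4-methylpent-3-en-1-yl)cyclohex-2-en-1-one F10. Conjugate addition of Me2CuLi in the presence of TMSCl gives trimethyl{[(4R)-2,3,4-trimethyl-4-(4-methylpent-3-en-1-yl)cyclohex-1-en-1-yl]oxy}silane F11 (C3 epimers), and Pd(OAc)2 in MeCN (Saegusa–Ito oxidation) returns to the route at 13.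

**Further compounds**
F1 | step 8 | (3S,6R,8aR)-8a-ethyl-6-methyl-6-(4-methylpent-3-en-1-yl)-3-(propan-2-yl)-5-(prop-2-en-1-yl)hexahydro-5H-[1,3]oxazolo[3,2-a]pyridin-5-ol | CC[C@@]12CC[C@@](C)(CCC=C(C)C)C(O)(CC=C)N1[C@@H](C(C)C)CO2
F2 | step 8 | (5R)-5-methyl-5-(4-methylpent-3-en-1-yl)dec-1-ene-4,8-dione | C=CCC(=O)[C@](C)(CCC=C(C)C)CCC(=O)CC
F3 | step 8 | (4R)-2,4-dimethyl-4-(4-methylpent-3-en-1-yl)-3-(prop-2-en-1-yl)cyclohex-2-en-1-one | CC(C)=CCC[C@]1(C)CCC(=O)C(C)=C1CC=C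
F4 | step 8 | (4R)-3-[(2E)-6-[(2R,3R)-3-{2-[(2R)-3,3-dimethyloxiran-2-yl]ethyl}-3-methyloxiran-2-yl]-4-oxohex-2-en-1-yl]-2,4-dimethyl-4-(4-methylpent-3-en-1-yl)cyclohex-2-en-1-one | CC(C)=CCC[C@]1(C)CCC(=O)C(C)=C1C/C=C/C(=O)CC[C@H]1O[C@]1(C)CC[C@H]1OC1(C)C
F5 | step 8 | (4R)-3-[(3Z)-6-[(2R,3R)-3-{2-[(2R)-3,3-dimethyloxiran-2-yl]ethyl}-3-methyloxiran-2-yl]-4-[(triethylsilyl)oxy]hex-3-en-1-yl]-2,4-dimethyl-4-(4-methylpent-3-en-1-yl)cyclohex-2-en-1-one | CC(C)=CCC[C@]1(C)CCC(=O)C(C)=C1CC/C=C(\O[Si](CC)(CC)CC)CC[C@H]1O[C@]1(C)CC[C@H]1OC1(C)C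
F6 | step 9 | (3R,5aR,6R,9aR)-3-hydroxy-6-{2-[(6R)-3-hydroxy-2,6-dimethyl-6-(4-methylpent-3-en-1-yl)cyclohex-1-en-1-yl]ethyl}-2,2,5a-trimethyloctahydro-1-benzoxepin-7(2H)-one (carbinol epimers) | CC(C)=CCC[C@]1(C)CCC(O)C(C)=C1CC[C@@H]1[C@@]2(C)CC[C@@H](O)C(C)(C)O[C@@H]2CCC1=O
F7 | step 9 | (3R,5aR,6R,7S,9aR)-6-{2-[(6R)-3-hydroxy-2,6-dimethyl-6-(4-methylpent-3-en-1-yl)cyclohex-1-en-1-yl]ethyl}-2,2,5a,7-tetramethyldecahydro-1-benzoxepine-3,7-diol (carbinol epimers) | CC(C)=CCC[C@]1(C)CCC(O)C(C)=C1CC[C@@H]1[C@@]2(C)CC[C@@H](O)C(C)(C)O[C@@H]2CC[C@]1(C)O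
F8 | step 6 | (3S,6R,8aR)-8a-ethyl-6-methyl-6-(4-methylpent-3-en-1-yl)-3-(propan-2-yl)hexahydro-5H-[1,3]oxazolo[3,2-a]pyridin-5-ol | CC[C@@]12CC[C@@](C)(CCC=C(C)C)C(O)N1[C@@H](C(C)C)CO2
F9 | step 6 | (2R)-2-methyl-2-(4-methylpent-3-en-1-yl)-5-oxoheptanal | O=C[C@](C)(CCC=C(C)C)CCC(=O)CC
F10 | step 6 | (4R)-2,4-dimethyl-4-(4-methylpent-3-en-1-yl)cyclohex-2-en-1-one | CC(C)=CCC[C@]1(C)CCC(=O)C(C)=C1
F11 | step 6 | trimethyl{[(4R)-2,3,4-trimethyl-4-(4-methylpent-3-en-1-yl)cyclohex-1-en-1-yl]oxy}silane (C3 epimers) | CC(C)=CCC[C@]1(C)CCC(O[Si](C)(C)C)=C(C)C1C
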